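## Analysis of the target

Neonambiquinone A (19) is a para-terphenyl whose central ring is a 1,4-benzoquinone, numbered here C1(=O), C2(OAc), C3(4-hydroxyphenyl), C4(=O), C5(H), C6(4-hydroxyphenyl). There is one ring to build and no stereocentre, so every difficulty is one of constitution and chemoselectivity. The quinone is oxygenated unsymmetrically, with oxygen at C2 and hydrogen at C5 although the two aryl groups sit para, so a symmetric union of two aryl-C3 units delivers the wrong pattern. Three hydroxyls must be told apart, and the acetyl group has to end on the quinone oxygen, the most acidic and least nucleophilic of them, where it forms a vinylogous mixed anhydride that is the most labile acyl group in the molecule. The quinone itself is reducible and electrophilic at the unsubstituted C5, and its enol acetate will not tolerate bases, nucleophiles or acyl-transfer catalysts once the phenols are free. The acetate is therefore best installed late, on a hydroxyquinone whose phenols carry groups removable under acidic, non-nucleophilic conditions. The strategy rests on the four-atom run C1(=O)–C2(O)=C3(aryl)–C4(O), which is an O-alkylated 3-hydroxy-4-arylbutenolide (an isotetronic acid) with the lactone carbonyl as C1, the enol-ether carbon as C2, the aryl-bearing carbon as C3 and the γ-carbon as C4. What is left, C5–C6 with its aryl group, is a 1-arylvinyl unit that can serve as a two-carbon acceptor.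

## Retrosynthetic reasoning

**19 ⇒ 18.** The two aryl O–Si bonds are cut last. Freeing the phenols only at the end means that no nucleophilic hydroxyl is present while the labile quinone acetate is made and handled. The forward step must desilylate under acidic, non-basic conditions.

**18 ⇒ 17 ⇒ 16.** The acetyl C–O bond is cut to give hydroxyquinone 17, in which the quinone hydroxyl is the only free one, so acetylation needs no selectivity. 17 is traced to its methyl ether 16, because a vinylogous acid cannot pass unprotected through a carbanion-based ring construction. A methyl ether on a quinone is a vinylogous ester and can be cleaved selectively beside aryl silyl ethers.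

**16 ⇒ 8 + 14 (through 15).** The ring is cut at C4–C5 and C6–C1. This separates a four-carbon piece holding all the ring oxygens and the C3 aryl group (sulfonyl butenolide 8) from a two-carbon piece holding the C6 aryl group (vinyl sulfone 14). The cut is made here because the polarities alternate naturally: C4 is a stabilised carbanion, C5 is the β-carbon of a vinyl sulfone, C6 becomes an α-sulfonyl carbanion, and C1 is a lactone carbonyl. What is gained is convergence, a para arrangement of the aryl groups that follows from the polarity of 14, and the quinone oxidation level from the loss of two sulfinate groups by way of enedione 15. The forward reaction must form both bonds in one operation and expel both sulfonyl groups.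

**8 ⇒ 6 + 7, and 6 ⇒ 5.** The C–S bond at the γ-carbon is cut to bromide 6 and sodium benzenesulfinate 7. The C–Br bond is traced to butenolide 5, whose γ-CH2 is allylic and next to oxygen, the natural site for radical bromination.

**5 ⇒ 4 ⇒ 3.** The aryl O–Si bond and then the enol O–CH3 bond are removed, leading to the dihydroxy compound 3. Methylation is placed first because it can exploit the higher acidity of the enolic hydroxyl. Once that is capped, silylation of the remaining phenol is unambiguous.

**3 ⇒ 1 + 2.** The butenolide is opened at the lactone C–O bond and at the bond between the aryl-bearing carbon and the CH2 group. This is an aldol disconnection to 4-hydroxyphenylpyruvic acid 1 and formaldehyde 2, and it delivers the whole ring of 3 in one step.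

**14 ⇒ 11 (through 12 and 13) ⇒ 10 ⇒ 9 + 7.** The terminal CH2 of 14 (the future C5) is removed, giving benzyl sulfone 11. The forward reaction is a Mannich-type methylenation through amine 12 and ammonium salt 13. Removing the silyl group gives 10, and cutting its benzylic C–S bond leads to 4-hydroxybenzyl alcohol 9 and, again, 7.

## Alternatives that were turned down

**Alternative 1: condensation of a glyoxylate with a symmetric diketone.**
- Disconnection: the ring is cut at C3–C4 and C5=C6. C3, C2, C1 and C6 with both aryl groups come from 1,4-bis{4-[(4-methoxybenzyl)oxy]phenyl}butane-2,3-dione A2, and C4 and C5 come from ethyl glyoxylate A3.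
- Forward key step: base would condense one benzylic carbon of A2 with the aldehyde carbon of A3 (Knoevenagel) and acylate the other benzylic carbon on the ester carbon of A3 (Claisen). Tautomerisation of the ring-closed product would give 2-hydroxy-3,6-bis{4-[(4-methoxybenzyl)oxy]phenyl}-1,4-benzoquinone A1.
- For: the symmetry of A2 removes any regiochemical question, the oxidation level is right without an oxidant, and A1 is already a hydroxyquinone, so no ether cleavage is needed. On step count this plan is shorter than the chosen one.
- Against:
  - In A2 an α-diketone is flanked by two benzylic methylenes, so it is strongly enolised and prone to self-condensation under base.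
  - After the first condensation the new alkene is doubly activated and invites Michael addition of a second molecule of A2.
  - Ring closure needs the ester group of the A3 unit cis to the diketone chain on the new double bond.
  - Two condensations of different type must occur in one flask in the right order, with nothing in the substrate to enforce it.
  - The benzyl-type ethers of A1 would have to come off by oxidation or acid beside the quinone and its acetate, which is harsher than fluoride.
- Comparison: the chosen route costs a few more steps but gives every new bond a fixed polarity and a fixed place in the sequence.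

**Alternative 2: squarate ring expansion through a dienylketene.**
- Disconnection: only the C4–C5 bond is formed in the ring-making step. The precursor is 4-hydroxy-3-isopropoxy-2-[4-(tert-butyldimethylsilyloxy)phenyl]-4-{1-[4-(tert-butyldimethylsilyloxy)phenyl]vinyl}cyclobut-2-en-1-one A5. It is assembled from diisopropyl squarate A6 by two successive additions of aryl-bearing carbon nucleophiles. The four carbons of A6 become C1 to C4, and three of its oxygens stay on C1, C2 and C4.
- Forward key step: heating A5 opens the four-membered ring to the dienylketene (3Z)-4-hydroxy-3-isopropoxy-2,5-bis[4-(tert-butyldimethylsilyloxy)phenyl]hexa-1,3,5-trien-1-one A7. 6π-Electrocyclisation of A7 joins its ketene carbon (C4) to the vinyl CH2 (C5), and tautomerisation gives 2-isopropoxy-3,6-bis[4-(tert-butyldimethylsilyloxy)phenyl]benzene-1,4-diol A4. Oxidation of A4 to the quinone and the same three-step endgame would follow.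
- For: each substituent is placed by an addition whose site is dictated by the core of A6, and the key step is thermal, neutral and insensitive to sterics. The reaction type is well established for crowded quinones. On reliability of the key step this alternative is at least as strong as the chosen one, and probably stronger.
- Against: it needs two different organometallic nucleophiles made from halogenated silyloxyarenes (one of them a 1-arylvinyl metal), cryogenic additions to A6 and to the sensitive four-membered ring derived from it, and an extra oxidation after A4. It ends with the same ether cleavage, acetylation and desilylation, so it saves no steps.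
- Comparison: the chosen strategy offers cheap non-halogenated phenolic feedstocks (1 and 9), a single organolithium operation, and direct arrival at the quinone oxidation level. The price is a key step run on a donor and an acceptor that are less tried than the partners usual for its reaction type.

**Alternative 3: biomimetic head-to-tail dimerisation of an arylpyruvate thioester.**
- Disconnection: C3–C4 and C6–C1 are both cut, so the ring is two identical three-carbon units, two molecules of S-ethyl 3-[4-(tert-butyldimethylsilyloxy)phenyl]-2-oxopropanethioate A9.
- Forward key step: two Claisen condensations, each benzylic carbon of one molecule of A9 onto the thioester carbon of the other, close the ring at the tetraketone level. That is the keto tautomer of 2,5-dihydroxy-3,6-bis[4-(tert-butyldimethylsilyloxy)phenyl]-1,4-benzoquinone A8, so no oxidant is needed.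
- For: it is the shortest and most symmetric construction, it follows the way such pigments arise in nature, and A9 derives from the same feedstock 1. On ring-forming step count it beats every other plan.
- Against:
  - A8 carries oxygen at C5 where 19 has hydrogen. One of two equivalent hydroxyls of A8 would have to be activated statistically and removed reductively on a quinone, and the other then acetylated. This gives back the steps saved.
  - Without an enzyme, the benzylic carbon of A9 attacks the ketone of a second molecule (aldol) more readily than its thioester, and lactonisation then diverts the material from the six-membered ring.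
- Comparison: the chosen strategy builds the unsymmetrical C2-oxygen/C5-hydrogen pattern by construction, because only one of its two fragments carries ring oxygen.

Key step: step 9

## Route

Remark on the chemistry: the enolic hydroxyl of 3 is taken to be two to three pK units more acidic than its phenol, by analogy with the 2-hydroxyl of 3-O-alkyl ascorbic acids; step 2 depends on this.
Remark on the structures: compounds 6, 8, 12, 13 and 15 are racemic, and one enantiomer is drawn.

Step 1
Reactants: 1 4-hydroxyphenylpyruvic acid; 2 formaldehyde
Product: 3 3-hydroxy-4-(4-hydroxyphenyl)furan-2(5H)-one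
Conditions: 37% aq. HCHO (1.1 equiv), K2CO3, H2O, 0 °C → rt; then 2 M HCl to pH 1
Reagents that add atoms: none
Why: Base-mediated cross-aldol (Tollens-type hydroxymethylation) of the arylpyruvate enolate at its benzylic carbon, followed on acidification by lactonisation of the γ-hydroxy-α-keto acid, which rests as the aryl-conjugated enol. With about one equivalent of formaldehyde at room temperature, hydroxymethylation of the phenoxide ring should be much slower than the aldol.

Step 2
Reactants: 3 3-hydroxy-4-(4-hydroxyphenyl)furan-2(5H)-one
Product: 4 4-(4-hydroxyphenyl)-3-methoxyfuran-2(5H)-one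
Conditions: TMSCHN2 (1.2 equiv), MeOH–toluene, 0 °C → rt
Reagents that add atoms: (trimethylsilyl)diazomethane, C[Si](C)(C)C=[N+]=[N-]
Why: O-Methylation of an acidic enol by a diazoalkane; proton transfer to the diazo carbon is rate-limiting, so the α-keto-lactone enol should react while the less acidic phenol is left. Diazoalkanes methylate such enols on oxygen, not on carbon.

Step 3
Reactants: 4 4-(4-hydroxyphenyl)-3-methoxyfuran-2(5H)-one
Product: 5 4-[4-(tert-butyldimethylsilyloxy)phenyl]-3-methoxyfuran-2(5H)-one
Conditions: TBSCl, imidazole, DMF, rt
Reagents that add atoms: tert-butyldimethylsilyl chloride, CC(C)(C)[Si](C)(C)Cl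
Why: Standard imidazole-promoted silylation of the only remaining hydroxyl; the enol ether and lactone are inert.

Step 4
Reactants: 5 4-[4-(tert-butyldimethylsilyloxy)phenyl]-3-methoxyfuran-2(5H)-one
Product: 6 5-bromo-4-[4-(tert-butyldimethylsilyloxy)phenyl]-3-methoxyfuran-2(5H)-one (racemic)
Conditions: NBS (1.05 equiv), AIBN (cat.), PhCF3, 80 °C; used crude
Reagents that add atoms: N-bromosuccinimide, O=C1CCC(=O)N1Br
Why: Wohl–Ziegler bromination; the C5 hydrogens are allylic and next to the ring oxygen, so the radical is captodatively stabilised, and the non-polar medium disfavours ionic bromination of the arene. The new stereocentre is formed racemic and is lost in step 9.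

Step 5
Reactants: 6 5-bromo-4-[4-(tert-butyldimethylsilyloxy)phenyl]-3-methoxyfuran-2(5H)-one; 7 sodium benzenesulfinate (PhSO2Na)
Product: 8 3-methoxy-4-[4-(tert-butyldimethylsilyloxy)phenyl]-5-(phenylsulfonyl)furan-2(5H)-one (racemic)
Conditions: DMF, 0 °C → rt
Reagents that add atoms: none
Why: S-Alkylation of the sulfinate by an allylic α-acyloxy bromide that ionises readily. The sulfone is the thermodynamic product, and any O-bound sulfinate ester should re-ionise and collapse to it.

Step 6
Reactants: 9 4-hydroxybenzyl alcohol; 7 sodium benzenesulfinate (PhSO2Na)
Product: 10 4-[(phenylsulfonyl)methyl]phenol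
Conditions: AcOH–H2O, 80 °C
Reagents that add atoms: none
Why: Acid-promoted ionisation of the 4-hydroxybenzyl alcohol to a p-quinone methide (benzylic cation), which the sulfinate captures at sulfur faster than the phenol can self-condense.

Step 7
Reactants: 10 4-[(phenylsulfonyl)methyl]phenol
Product: 11 tert-butyldimethyl{4-[(phenylsulfonyl)methyl]phenoxy}silane
Conditions: TBSCl, imidazole, DMF, rt
Reagents that add atoms: tert-butyldimethylsilyl chloride, CC(C)(C)[Si](C)(C)Cl
Why: Standard phenol silylation; the sulfone is inert.

Step 8
Reactants: 11 tert-butyldimethyl{4-[(phenylsulfonyl)methyl]phenoxy}silane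
Product: 14 tert-butyldimethyl{4-[1-(phenylsulfonyl)vinyl]phenoxy}silane, via Mannich base 12 (not isolated), via ammonium iodide 13 (not isolated)
Conditions: n-BuLi, THF, −78 °C; CH2=NMe2+ I−, −78 °C → rt; then MeI, MeCN, rt; K2CO3, rt
Reagents that add atoms: N,N-dimethylmethyleneiminium iodide (Eschenmoser's salt), C=[N+](C)C.[I-]; iodomethane, CI (its methyl group enters 13 and leaves again as trimethylamine)
Why: Mannich methylenation: the α-sulfonyl benzylic carbanion adds to the iminium salt to give 12, quaternisation gives 13, and mild base effects E1cB loss of trimethylamine. Lithiation at low temperature leaves the aryl silyl ether untouched.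

Step 9
Reactants: 8 3-methoxy-4-[4-(tert-butyldimethylsilyloxy)phenyl]-5-(phenylsulfonyl)furan-2(5H)-one; 14 tert-butyldimethyl{4-[1-(phenylsulfonyl)vinyl]phenoxy}silane
Product: 16 2-methoxy-3,6-bis[4-(tert-butyldimethylsilyloxy)phenyl]-1,4-benzoquinone, via sulfonyl enedione 15 (not isolated)
Conditions: LiOtBu (2.2 equiv), THF, −78 °C; then 14 (1.2 equiv), −78 → 0 °C; pH 7 phosphate buffer
Reagents that add atoms: none
Why: LiOtBu removes the γ-proton of 8 (furanone C5, the future quinone C4), which is acidified by the sulfonyl group, the ring oxygen and vinylogy to the lactone carbonyl, and the resulting 2-oxidofuran anion adds through that carbon to the unsubstituted CH2 terminus of 14 (the future C5). The α-sulfonyl benzylic carbanion so formed (C6) attacks the lactone carbonyl (C1) in a Dieckmann-type 6-exo-trig closure of the only ring made here, giving a 7-oxanorbornene-type tetrahedral alkoxide. Breakdown of this intermediate cleaves the lactone C–O bond, and the alkoxide left on the sulfonyl-bearing C4 ejects benzenesulfinate and so unveils the C4 ketone of 15. A second equivalent of base enolises 15 toward C5, and E1cB elimination of the remaining sulfinate from C6 on warming delivers 16 already as a quinone, so that no oxidant is called for. The reaction type is the Hauser–Kraus annulation of sulfonyl-stabilised lactone anions with Michael acceptors, applied here to a butenolide donor that is not benzo-fused and to a 1-arylvinyl sulfone whose activating group also serves as the second leaving group. The stereocentres that appear at C4 and C6 on the way are both destroyed, so no stereocontrol is required. The selectivity needed is regiochemical: the sulfone polarises 14 so that only its CH2 carbon is electrophilic, which is also the unhindered terminus, and this puts the aryl-bearing C6 next to C1 and the two aryl rings para, while attack of the donor through its γ-carbon rather than its α-carbon is the only path that leads on to ring closure and irreversible sulfinate loss. The methyl enol ether keeps the lactone carbonyl electrophilic, the aryl silyl ethers should be inert to the hindered alkoxide at low temperature, and holding back the elimination until the donor anion is consumed keeps the quinone away from carbanions.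

Step 10
Reactants: 16 2-methoxy-3,6-bis[4-(tert-butyldimethylsilyloxy)phenyl]-1,4-benzoquinone
Product: 17 2-hydroxy-3,6-bis[4-(tert-butyldimethylsilyloxy)phenyl]-1,4-benzoquinone
Conditions: BCl3 (1 M in CH2Cl2, 1.5 equiv), CH2Cl2, −78 → 0 °C; then H2O
Reagents that add atoms: none
Why: Lewis-acid cleavage of a vinylogous methyl ester: BCl3 is held by the C1 carbonyl and the adjacent methoxy oxygen, and chloride removes the methyl group by SN2. Aryl silyl ethers should survive these low-temperature conditions.

Step 11
Reactants: 17 2-hydroxy-3,6-bis[4-(tert-butyldimethylsilyloxy)phenyl]-1,4-benzoquinone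
Product: 18 2-acetoxy-3,6-bis[4-(tert-butyldimethylsilyloxy)phenyl]-1,4-benzoquinone
Conditions: Ac2O, pyridine, CH2Cl2, 0 °C
Reagents that add atoms: acetic anhydride, CC(=O)OC(C)=O
Why: O-Acylation of a hydroxyquinone (a vinylogous carboxylic acid), which is the only free hydroxyl. The ambident anion should give the para-quinone ester, since an ortho-quinone ester formed at the C4 oxygen would revert by pyridine-mediated acyl transfer.

Step 12
Reactants: 18 2-acetoxy-3,6-bis[4-(tert-butyldimethylsilyloxy)phenyl]-1,4-benzoquinone
Product: 19 neonambiquinone A, 2-acetoxy-3,6-bis(4-hydroxyphenyl)-1,4-benzoquinone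
Conditions: HF·pyridine, THF, 0 °C → rt; pH 7 buffer
Reagents that add atoms: none
Why: Cleavage of aryl silyl ethers by an acidic fluoride source. The medium is acidic and holds no strong nucleophile, so the quinone and its vinylogous-anhydride acetate should survive and acyl transfer to the new phenols is not catalysed.

## Compound list

1 | 4-hydroxyphenylpyruvic acid | O=C(O)C(=O)Cc1ccc(O)cc1 | starting material
2 | formaldehyde | C=O | starting material
3 | 3-hydroxy-4-(4-hydroxyphenyl)furan-2(5H)-one | O=C1OCC(c2ccc(O)cc2)=C1O | intermediate
4 | 4-(4-hydroxyphenyl)-3-methoxyfuran-2(5H)-one | COC1=C(c2ccc(O)cc2)COC1=O | intermediate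
5 | 4-[4-(tert-butyldimethylsilyloxy)phenyl]-3-methoxyfuran-2(5H)-one | COC1=C(c2ccc(O[Si](C)(C)C(C)(C)C)cc2)COC1=O | intermediate
6 | 5-bromo-4-[4-(tert-butyldimethylsilyloxy)phenyl]-3-methoxyfuran-2(5H)-one (racemic, one enantiomer drawn) | COC1=C(c2ccc(O[Si](C)(C)C(C)(C)C)cc2)[C@@H](Br)OC1=O | intermediate
7 | sodium benzenesulfinate | [Na+].[O-]S(=O)c1ccccc1 | starting material
8 | 3-methoxy-4-[4-(tert-butyldimethylsilyloxy)phenyl]-5-(phenylsulfonyl)furan-2(5H)-one (racemic, one enantiomer drawn) | COC1=C(c2ccc(O[Si](C)(C)C(C)(C)C)cc2)[C@@H](S(=O)(=O)c2ccccc2)OC1=O | intermediate
9 | 4-hydroxybenzyl alcohol | OCc1ccc(O)cc1 | starting material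
10 | 4-[(phenylsulfonyl)methyl]phenol | O=S(=O)(Cc1ccc(O)cc1)c1ccccc1 | intermediate
11 | tert-butyldimethyl{4-[(phenylsulfonyl)methyl]phenoxy}silane | CC(C)(C)[Si](C)(C)Oc1ccc(CS(=O)(=O)c2ccccc2)cc1 | intermediate
12 | 2-[4-(tert-butyldimethylsilyloxy)phenyl]-N,N-dimethyl-2-(phenylsulfonyl)ethan-1-amine (racemic, one enantiomer drawn; formed in the flask, not isolated) | CN(C)C[C@H](c1ccc(O[Si](C)(C)C(C)(C)C)cc1)S(=O)(=O)c1ccccc1 | intermediate
13 | 2-[4-(tert-butyldimethylsilyloxy)phenyl]-N,N,N-trimethyl-2-(phenylsulfonyl)ethan-1-aminium iodide (racemic, one enantiomer drawn; formed in the flask, not isolated) | C[N+](C)(C)C[C@H](c1ccc(O[Si](C)(C)C(C)(C)C)cc1)S(=O)(=O)c1ccccc1.[I-] | intermediate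
14 | tert-butyldimethyl{4-[1-(phenylsulfonyl)vinyl]phenoxy}silane | C=C(c1ccc(O[Si](C)(C)C(C)(C)C)cc1)S(=O)(=O)c1ccccc1 | intermediate
15 | 2-methoxy-3,6-bis[4-(tert-butyldimethylsilyloxy)phenyl]-6-(phenylsulfonyl)cyclohex-2-ene-1,4-dione (racemic, one enantiomer drawn; formed in the flask, not isolated) | COC1=C(c2ccc(O[Si](C)(C)C(C)(C)C)cc2)C(=O)C[C@@](c2ccc(O[Si](C)(C)C(C)(C)C)cc2)(S(=O)(=O)c2ccccc2)C1=O | intermediate
16 | 2-methoxy-3,6-bis[4-(tert-butyldimethylsilyloxy)phenyl]-1,4-benzoquinone | COC1=C(c2ccc(O[Si](C)(C)C(C)(C)C)cc2)C(=O)C=C(c2ccc(O[Si](C)(C)C(C)(C)C)cc2)C1=O | intermediate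
17 | 2-hydroxy-3,6-bis[4-(tert-butyldimethylsilyloxy)phenyl]-1,4-benzoquinone | OC1=C(c2ccc(O[Si](C)(C)C(C)(C)C)cc2)C(=O)C=C(c2ccc(O[Si](C)(C)C(C)(C)C)cc2)C1=O | intermediate
18 | 2-acetoxy-3,6-bis[4-(tert-butyldimethylsilyloxy)phenyl]-1,4-benzoquinone | CC(=O)OC1=C(c2ccc(O[Si](C)(C)C(C)(C)C)cc2)C(=O)C=C(c2ccc(O[Si](C)(C)C(C)(C)C)cc2)C1=O | intermediate
19 | neonambiquinone A, 2-acetoxy-3,6-bis(4-hydroxyphenyl)-1,4-benzoquinone | CC(=O)OC1=C(c2ccc(O)cc2)C(=O)C=C(c2ccc(O)cc2)C1=O | target

## Step count and least certain steps

Total: 12 steps. Longest linear sequence: 9 steps (steps 1–5 and 9–12, from 1 to 19). The vinyl sulfone branch (steps 6–8) has 3 steps.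

**Step 9 (key step).** What may go wrong: ring closure of the hindered tertiary α-sulfonyl carbanion onto the lactone may be slow, which would allow retro-Michael reaction and anionic oligomerisation of the vinyl sulfone. Once the quinone appears, electron transfer from remaining carbanions and conjugate addition of sulfinate at C5 (favoured if the work-up turns acidic) would erode the product. Fallback, from 5 and 14, rejoining at 16: the ring is closed one oxidation level lower, so that neither a quinone nor a second leaving group is present during the carbanion chemistry. Butenolide 5, not its sulfone, is deprotonated at its γ-carbon with LiHMDS in THF at −78 °C and combined with 14. Vinylogous Michael addition and the same Dieckmann-type closure should stop at 4-hydroxy-2-methoxy-3,6-bis[4-(tert-butyldimethylsilyloxy)phenyl]-6-(phenylsulfonyl)cyclohex-2-en-1-one F1 (mixture of diastereomers), because the alkoxide released from the lactone now sits on a CH carbon and has nothing to expel. Oxidation of the allylic alcohol of F1 with Dess–Martin periodinane gives enedione 15, and Et3N in CH2Cl2 then effects the E1cB loss of sulfinate to give 16.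

**Step 2.** What may go wrong: insufficient discrimination between the two hydroxyls if the acidity gap is smaller than assumed, so that the phenol is methylated as well. Fallback, from 3, rejoining at 4: acid-catalysed enol-ether formation (HC(OMe)3, MeOH, cat. TsOH, reflux), as used for the methyl enol ethers of cyclic 1,2-diones. It proceeds through the keto tautomer and its ketal, a path open only to the α-keto-lactone oxygen and not to a phenol, so the selectivity no longer depends on acidity. No new compound is made.

**Step 4.** What may go wrong: ionic bromination of the electron-rich silyloxyarene or of the enol ether instead of radical substitution at C5, over-bromination at C5, and hydrolysis of the bromide on handling. Fallback, from 5, rejoining at 8: the γ-carbon is oxidised by oxygen transfer instead of by a bromine radical. TBSOTf and Et3N convert 5 into tert-butyl({3-methoxy-4-[4-(tert-butyldimethylsilyloxy)phenyl]furan-2-yl}oxy)dimethylsilane F2. Dimethyldioxirane in acetone at −78 °C oxidises this 2-silyloxyfuran to the γ-hydroxybutenolide 5-hydroxy-3-methoxy-4-[4-(tert-butyldimethylsilyloxy)phenyl]furan-2(5H)-one F3. Sodium benzenesulfinate 7 in AcOH then exchanges the pseudo-acid hydroxyl of F3 for the sulfonyl group, as in the preparation of sulfonylphthalides from hydroxyphthalides, and gives 8.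

**Step 10.** What may go wrong: loss of the aryl silyl ethers to the Lewis acid before the hindered methyl ether is fully cleaved. Fallback, from 16, rejoining at 17: hydrolysis of the vinylogous ester by addition–elimination at C2 (aqueous HCl in dioxane, 50 °C) instead of dealkylation at the methyl carbon. Aryl silyl ethers should tolerate dilute aqueous acid better than boron halides. No new compound is made.

**Step 12.** What may go wrong: acetyl transfer from the activated quinone ester to the liberated phenols, or hydrolysis of that ester during desilylation and work-up. Fallback, from 17, rejoining at 19: the order of the last two operations is reversed. HF·pyridine removes both silyl groups from 17, where nothing labile is present, to give 2-hydroxy-3,6-bis(4-hydroxyphenyl)-1,4-benzoquinone F4. One equivalent of Et3N in THF at −78 °C then ionises only the quinone hydroxyl (the vinylogous carboxylic acid), and one equivalent of acetyl chloride acylates that anion, while the neutral phenols should not react without free base.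

## Further compounds

F1 | step 9 | 4-hydroxy-2-methoxy-3,6-bis[4-(tert-butyldimethylsilyloxy)phenyl]-6-(phenylsulfonyl)cyclohex-2-en-1-one (mixture of diastereomers, racemic) | COC1=C(c2ccc(O[Si](C)(C)C(C)(C)C)cc2)C(O)CC(c2ccc(O[Si](C)(C)C(C)(C)C)cc2)(S(=O)(=O)c2ccccc2)C1=O
F0 | step 2 | none | none
F2 | step 4 | tert-butyl({3-methoxy-4-[4-(tert-butyldimethylsilyloxy)phenyl]furan-2-yl}oxy)dimethylsilane | COc1c(O[Si](C)(C)C(C)(C)C)occ1-c1ccc(O[Si](C)(C)C(C)(C)C)cc1
F3 | step 4 | 5-hydroxy-3-methoxy-4-[4-(tert-butyldimethylsilyloxy)phenyl]furan-2(5H)-one (racemic, one enantiomer drawn) | COC1=C(c2ccc(O[Si](C)(C)C(C)(C)C)cc2)[C@@H](O)OC1=O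
F0 | step 10 | none | none
F4 | step 12 | 2-hydroxy-3,6-bis(4-hydroxyphenyl)-1,4-benzoquinone | OC1=C(c2ccc(O)cc2)C(=O)C=C(c2ccc(O)cc2)C1=O
A1 | alternative 1 | 2-hydroxy-3,6-bis{4-[(4-methoxybenzyl)oxy]phenyl}-1,4-benzoquinone | OC1=C(c2ccc(OCc3ccc(OC)cc3)cc2)C(=O)C=C(c2ccc(OCc3ccc(OC)cc3)cc2)C1=O
A2 | alternative 1 | 1,4-bis{4-[(4-methoxybenzyl)oxy]phenyl}butane-2,3-dione | COc1ccc(COc2ccc(CC(=O)C(=O)Cc3ccc(OCc4ccc(OC)cc4)cc3)cc2)cc1
A3 | alternative 1 | ethyl glyoxylate | CCOC(=O)C=O
A4 | alternative 2 | 2-isopropoxy-3,6-bis[4-(tert-butyldimethylsilyloxy)phenyl]benzene-1,4-diol | CC(C)Oc1c(O)c(c2ccc(O[Si](C)(C)C(C)(C)C)cc2)cc(O)c1c3ccc(O[Si](C)(C)C(C)(C)C)cc3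
A5 | alternative 2 | 4-hydroxy-3-isopropoxy-2-[4-(tert-butyldimethylsilyloxy)phenyl]-4-{1-[4-(tert-butyldimethylsilyloxy)phenyl]vinyl}cyclobut-2-en-1-one (racemic, one enantiomer drawn) | C=C(c1ccc(O[Si](C)(C)C(C)(C)C)cc1)[C@]1(O)C(OC(C)C)=C(c2ccc(O[Si](C)(C)C(C)(C)C)cc2)C1=O
A6 | alternative 2 | diisopropyl squarate | CC(C)OC1=C(OC(C)C)C(=O)C1=O
A7 | alternative 2 | (3Z)-4-hydroxy-3-isopropoxy-2,5-bis[4-(tert-butyldimethylsilyloxy)phenyl]hexa-1,3,5-trien-1-one | O=C=C(c1ccc(O[Si](C)(C)C(C)(C)C)cc1)/C(OC(C)C)=C(O)\C(=C)c1ccc(O[Si](C)(C)C(C)(C)C)cc1
A8 | alternative 3 | 2,5-dihydroxy-3,6-bis[4-(tert-butyldimethylsilyloxy)phenyl]-1,4-benzoquinone | O=C1C(O)=C(c2ccc(O[Si](C)(C)C(C)(C)C)cc2)C(=O)C(O)=C1c3ccc(O[Si](C)(C)C(C)(C)C)cc3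
A9 | alternative 3 | S-ethyl 3-[4-(tert-butyldimethylsilyloxy)phenyl]-2-oxopropanethioate | CCSC(=O)C(=O)Cc1ccc(O[Si](C)(C)C(C)(C)C)cc1
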